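Locants: decalin C1–C8a (C2 = carbinol carrying the cyclopentane, C4a = angular-methyl carbon, C5 = CHBr, C8 = C(Me)OH, C8a = ring-fusion carbinol; ring A = C1–C4, C4a, C8a; ring B = C4a–C8a); cyclopentane C1′ (quaternary, on C2), C2′ (CHOH), C3′, C4′ (CHBr), C5′ (CMe2).
Retrosynthesis: C5–Br and C4′–Br (alkenyl bromide hydrogenation; bromide conjugate addition), C2–OH and C2′–OH (epoxide opening, ketone reduction), C1′–CH3 (enolate methylation), C2–C1′ (aldol condensation with 4,4-dimethylcyclopent-2-enone), then C3–C4 together with C4a–C8a, then the chain back to geraniol.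
Enabling feature: C3 and C8a stand 1,4 across ring A and both C8a and C2 carry oxygen, so C1, C2, C3, C8a and the C8a oxygen can be written as a 3-oxygenated furan. Its Diels–Alder reaction with the C4=C4a isopropenyl ketone (C5 carbonyl = future CHBr), tethered through C8–C7–C6, closes rings A and B at once; the extra C3–O bond is cut later with SmI2.
Forward: geraniol → (S)-alkynol (C8) → furanone enone → cycloaddition (rings A and B, oxygen bridge) → cyclopentenone joined at C2 → bridge opened → C1′ methyl → C4′ bromide → C2 and C2′ carbinols → C5 bromide → deprotection.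
Stereochemistry: C8 from Sharpless epoxidation; C4a and C8a (trans fusion) from the exo-tethered cycloaddition under control of C8; C1′ from catalyst-controlled methylation; C2 from C8a-hydroxyl-directed epoxidation and diaxial hydride opening; C4′, C2′ and C5 from substrate control.

Key step: step 10

Remark: 6, 7, 9, 10 and 11 are carried as epimer mixtures at the future C5, 17–20 as mixtures at C2/C1′ or of alkene isomers, and 21 as C1′ epimers; these centres are erased or reset later, so their SMILES leave them open.

Step 1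
Reactants: 1 geraniol
Product: 2 (2S,3S)-2,3-epoxygeraniol
Conditions: Ti(OiPr)4 (5 mol %), L-(+)-diethyl tartrate (6 mol %), t-BuOOH, 4 Å sieves, CH2Cl2, −20 °C
Reagents that add atoms: tert-butyl hydroperoxide, CC(C)(C)OO
Why: Sharpless asymmetric epoxidation of the allylic alcohol, in which the L-(+)-tartrate/titanium catalyst delivers oxygen to one face of the 2,3-alkene and so sets the tertiary C–O centre that becomes C8 (S).

Step 2
Reactants: 2 (2S,3S)-2,3-epoxygeraniol
Product: 3 (2R,3S)-1-chloro-2,3-epoxy-3,7-dimethyloct-6-ene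
Conditions: PPh3, CCl4, NaHCO3, reflux
Reagents that add atoms: carbon tetrachloride, ClC(Cl)(Cl)Cl
Why: Appel chlorination of the primary alcohol under neutral conditions that leave the epoxide and its two stereocentres untouched.

Step 3
Reactants: 3 (2R,3S)-1-chloro-2,3-epoxy-3,7-dimethyloct-6-ene
Product: 4 (S)-3,7-dimethyloct-6-en-1-yn-3-ol
Conditions: n-BuLi (3.2 equiv), THF, −40 °C
Reagents that add atoms: none
Why: Base-induced double elimination of a 2,3-epoxy chloride (α-deprotonation with epoxide opening to the chloroalkenyl alkoxide, then dehydrochlorination) gives the terminal alkyne; the tertiary C–O bond is not broken, so C8 keeps its configuration.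

Step 4
Reactants: 4 (S)-3,7-dimethyloct-6-en-1-yn-3-ol
Product: 5 (S)-3-(tert-butyldimethylsilyloxy)-3,7-dimethyloct-6-en-1-yne
Conditions: TBSOTf, 2,6-lutidine, CH2Cl2, 0 °C
Reagents that add atoms: tert-butyldimethylsilyl triflate, CC(C)(C)[Si](C)(C)OS(=O)(=O)C(F)(F)F
Why: Silylation of the tertiary propargylic alcohol with the silyl triflate protects the future C8 hydroxyl through all later steps.

Step 5
Reactants: 5 (S)-3-(tert-butyldimethylsilyloxy)-3,7-dimethyloct-6-en-1-yne
Product: 6 6,7-epoxide of 5
Conditions: mCPBA, NaHCO3, CH2Cl2, 0 °C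
Reagents that add atoms: 3-chloroperbenzoic acid, OOC(=O)c1cccc(Cl)c1
Why: Prilezhaev epoxidation occurs at the electron-rich trisubstituted alkene and not at the alkyne; the new centre (future C5) is formed without control because it is later oxidised.

Step 6
Reactants: 6 6,7-epoxide of 5
Product: 7 (6S)-6-(tert-butyldimethylsilyloxy)-2,6-dimethyloct-1-en-7-yn-3-ol
Conditions: Et2AlCl, lithium 2,2,6,6-tetramethylpiperidide (4 equiv each), toluene, 0 °C
Reagents that add atoms: none
Why: Aluminium-amide-mediated isomerisation of the trisubstituted epoxide to the allylic alcohol by syn β-elimination with removal of a methyl proton gives the secondary alcohol flanked by the isopropenyl group.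

Step 7
Reactants: 7 (6S)-6-(tert-butyldimethylsilyloxy)-2,6-dimethyloct-1-en-7-yn-3-ol; 8 2-(tert-butyldimethylsilyloxy)-N-methoxy-N-methylacetamide
Product: 9 (5S)-1,5-bis(tert-butyldimethylsilyloxy)-8-hydroxy-5,9-dimethyldec-9-en-3-yn-2-one
Conditions: n-BuLi (2.1 equiv), THF, −78 °C; then 8, −78 to −20 °C
Reagents that add atoms: none
Why: Acylation of the lithium acetylide (formed beside the lithium alkoxide) by the Weinreb amide stops at the ynone because of the chelated tetrahedral intermediate.

Step 8
Reactants: 9 (5S)-1,5-bis(tert-butyldimethylsilyloxy)-8-hydroxy-5,9-dimethyldec-9-en-3-yn-2-one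
Product: 11 5-[(2S)-2-(tert-butyldimethylsilyloxy)-5-hydroxy-6-methylhept-6-en-2-yl]furan-3(2H)-one, via hydroxy ynone 10 (not isolated)
Conditions: camphorsulfonic acid (10 mol %), MeOH, 0 °C; then Et2NH (0.3 equiv), EtOH, 22 °C
Reagents that add atoms: none
Why: Acid methanolysis removes only the primary silyl ether, and the freed α′-hydroxy ynone closes by amine-promoted 5-endo-dig oxa-Michael addition to the 3(2H)-furanone.

Step 9
Reactants: 11 5-[(2S)-2-(tert-butyldimethylsilyloxy)-5-hydroxy-6-methylhept-6-en-2-yl]furan-3(2H)-one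
Product: 12 5-[(2S)-2-(tert-butyldimethylsilyloxy)-6-methyl-5-oxohept-6-en-2-yl]furan-3(2H)-one
Conditions: Dess–Martin periodinane, NaHCO3, CH2Cl2, 22 °C
Reagents that add atoms: none
Why: Dess–Martin oxidation of the secondary allylic alcohol gives the isopropenyl ketone that serves as the dienophile and removes the uncontrolled C5 centre.

Step 10
Reactants: 12 5-[(2S)-2-(tert-butyldimethylsilyloxy)-6-methyl-5-oxohept-6-en-2-yl]furan-3(2H)-one
Product: 15 oxa-bridged diketone (8-silyloxy-4a,8-dimethyl-3,8a-epoxydecalin-2,5-dione), via silyloxyfuran 13 (not isolated), via cycloadduct silyl enol ether 14 (not isolated)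
Conditions: TBSOTf (1.05 equiv), Et3N, CH2Cl2, −78 °C; then toluene, 80 °C; then 0.5 M HCl, THF, 0 °C
Reagents that add atoms: none
Why: Soft enolisation of the furanone methylene (future C3), far more acidic than the enone α′-position because deprotonation gives an aromatic furanolate, forms the 3-silyloxyfuran 13, whose electron-rich C3 is polarity-matched with the enone β-carbon C4, and a concerted asynchronous intramolecular [4+2] cycloaddition then forms C3–C4 and C4a–C8a. The closest known reaction types are the intramolecular Diels–Alder reaction of 2-alkylfurans carrying an enone in the side chain and the Diels–Alder reactions of 3-alkoxy- and 3-silyloxyfurans. Ring A closes as the carbocycle of the 7-oxanorbornene in the cycloaddition proper, and ring B closes through the four-atom tether C8–C7–C6–C5, which can bridge the furan terminus C8a and the dienophile carbon C4a only on the side of the ring oxygen (tether exo). This constraint places the C4a methyl endo, anti to the C3–O–C8a bridge that fixes C3 and C8a relative to each other, so the ring fusion is trans once the bridge is cut, and the furan face is chosen by C8 through a chair-like tether with the C8 methyl equatorial and the silyloxy group axial, which avoids a 1,3-diaxial methyl/methyl contact with the C4a methyl. The step needs a favourable equilibrium and an intact bridge: the quaternary C8 (gem-disubstituent effect) and the matched diene/dienophile pair favour the adduct, and C-protonation of the silyl enol ether 14 by dilute acid gives ketone 15, which can no longer revert.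

Step 11
Reactants: 15 oxa-bridged diketone; 16 4,4-dimethylcyclopent-2-en-1-one
Product: 19 oxa-bridged dienone (C2 alkylidene: 2-(2,2-dimethyl-5-oxocyclopent-3-en-1-ylidene) derivative of 15), via aldol adduct 17 (not isolated), via tertiary mesylate 18 (not isolated)
Conditions: 16, LiN(i-Pr)2 (1.1 equiv), THF, −78 °C; then 15, −78 °C; then MsCl, −78 to 0 °C; then DBU, 22 °C
Reagents that add atoms: none
Why: Directed aldol addition of the kinetic α′-lithium enolate of 16 (its only enolisable site) to the strained α-oxygenated C2 ketone, which is far more electrophilic than the C5 ketone next to the quaternary C4a, followed by mesylation and E1cB elimination gives the alkylidene; the alkene geometry is of no consequence.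

Step 12
Reactants: 19 oxa-bridged dienone
Product: 20 oxa-bridged dienone with C5 alkenyl bromide (5-bromo-5,6-ene)
Conditions: P(OPh)3, Br2, CH2Cl2, −60 °C; then Et3N, 19, −60 to 22 °C
Reagents that add atoms: bromine (delivered as the triphenyl phosphite–bromine adduct), BrBr
Why: Conversion of an enolisable ketone into the alkenyl bromide by the bromophosphonium reagent from triphenyl phosphite and bromine; C5 can enolise only towards C6 and the cross-conjugated dienone carbonyl has no α-hydrogen.

Step 13
Reactants: 20 oxa-bridged dienone with C5 alkenyl bromide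
Product: 21 ring-opened hydroxy enone (C8a–OH free, C2=C3 alkene, C1′–H)
Conditions: SmI2 (2.2 equiv), MeOH, THF, −78 °C
Reagents that add atoms: none
Why: Samarium diiodide reduction of the dienone gives a dienolate radical anion that expels the γ-alkoxide (the strained C3–O bond of the bridge), as in reductions of γ-oxygenated enones, and kinetic α-protonation leaves the C2=C3 alkene and the free C8a hydroxyl; C1′ is formed as a mixture that the next step resets.

Step 14
Reactants: 21 ring-opened hydroxy enone
Product: 22 C1′-methylated enone (quaternary C1′)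
Conditions: MeI, 50% aq. KOH, toluene, O-allyl-N-(9-anthracenylmethyl)cinchonidinium bromide (10 mol %), −20 °C
Reagents that add atoms: iodomethane, CI
Why: Asymmetric phase-transfer alkylation of an α-substituted cyclic ketone: the most acidic proton (C1′–H, α to the ketone and allylic) is removed, the extended enolate is methylated at its α-carbon, and the chiral ammonium ion pair selects the enolate face at C1′, which lies too far from the decalin stereocentres for them to interfere.

Step 15
Reactants: 22 C1′-methylated enone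
Product: 24 β-bromo ketone (C4′–Br cis to the decalinyl group), via bromo silyl enol ether 23 (not isolated)
Conditions: Me3SiBr (3 equiv), Et3N (1.1 equiv), CH2Cl2, −40 to 0 °C; then aq. citric acid, THF, 0 °C
Reagents that add atoms: bromotrimethylsilane, C[Si](C)(C)Br
Why: Conjugate addition of bromide to the silyl-activated cyclopentenone (halosilane 1,4-addition) under reversible conditions gives the bromide cis to the large decalinyl group on C1′ (both pseudo-equatorial, avoiding a 1,3-diaxial Br/Me contact), and mild hydrolysis of the silyl enol ether and of the transient C8a silyl ether gives the β-bromo ketone.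

Step 16
Reactants: 24 β-bromo ketone
Product: 25 2,3-epoxide (oxygen syn to C8a–OH)
Conditions: VO(acac)2 (5 mol %), t-BuOOH, CH2Cl2, 0 to 22 °C
Reagents that add atoms: tert-butyl hydroperoxide, CC(C)(C)OO
Why: Vanadium-catalysed hydroxyl-directed epoxidation: the homoallylic axial C8a–OH delivers the peroxide to the C2=C3 alkene on its own face, which sets the C2–O bond syn to the C8a oxygen.

Step 17
Reactants: 25 2,3-epoxide
Product: 26 C2,C8a,C2′-triol with C8 silyl ether and C5 alkenyl bromide
Conditions: LiAlH4, THF, −78 to 0 °C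
Reagents that add atoms: none
Why: Hydride reduces the C2′ ketone from the face of the C1′ methyl (away from the decalinyl group and the C4′ bromide), giving the hydroxyl cis to both, and opens the epoxide at the secondary C3 in the trans-diaxial sense (Fürst–Plattner rule), giving the axial tertiary C2 alcohol.

Step 18
Reactants: 26 C2,C8a,C2′-triol with C5 alkenyl bromide
Product: 27 C8 silyl ether of the target
Conditions: Mn(dpm)3 (10 mol %; dpm = 2,2,6,6-tetramethylheptane-3,5-dionate), PhSiH3, t-BuOOH, i-PrOH, 22 °C
Reagents that add atoms: none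
Why: Manganese-hydride hydrogen-atom-transfer hydrogenation of the alkenyl bromide (hydrogen atom to C6, then to the α-bromo radical at C5) reduces the alkene without loss of bromine and delivers the second hydrogen axially, anti to the C4a methyl, to give the equatorial bromide.

Step 19
Reactants: 27 C8 silyl ether of the target
Product: 28 target, (2S,4aR,5R,8S,8aS)-5-bromo-2-[(1S,2R,4S)-4-bromo-2-hydroxy-1,5,5-trimethylcyclopentyl]-4a,8-dimethyldecahydronaphthalene-2,8,8a-triol (locants as defined above)
Conditions: HF·pyridine, THF, 0 to 22 °C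
Reagents that add atoms: none
Why: Fluoride-mediated cleavage of the tertiary silyl ether under acidic, non-basic conditions frees the C8 hydroxyl without elimination of the secondary bromides.

Compound list
1 | geraniol, (2E)-3,7-dimethylocta-2,6-dien-1-ol | CC(C)=CCC/C(C)=C/CO | starting material
2 | (2S,3S)-2,3-epoxygeraniol | OC[C@@H]1O[C@@]1(C)CCC=C(C)C | intermediate
3 | (2R,3S)-1-chloro-2,3-epoxy-3,7-dimethyloct-6-ene (chloride of 2, same spatial arrangement) | ClC[C@@H]1O[C@@]1(C)CCC=C(C)C | intermediate
4 | (S)-3,7-dimethyloct-6-en-1-yn-3-ol | C#C[C@@](C)(O)CCC=C(C)C | intermediate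
5 | (S)-3-(tert-butyldimethylsilyloxy)-3,7-dimethyloct-6-en-1-yne | C#C[C@@](C)(O[Si](C)(C)C(C)(C)C)CCC=C(C)C | intermediate
6 | 6,7-epoxide of 5 (both epoxide epimers) | C#C[C@@](C)(O[Si](C)(C)C(C)(C)C)CCC1OC1(C)C | intermediate
7 | (6S)-6-(tert-butyldimethylsilyloxy)-2,6-dimethyloct-1-en-7-yn-3-ol (both C3 epimers) | C#C[C@@](C)(O[Si](C)(C)C(C)(C)C)CCC(O)C(C)=C | intermediate
8 | 2-(tert-butyldimethylsilyloxy)-N-methoxy-N-methylacetamide | CC(C)(C)[Si](C)(C)OCC(=O)N(C)OC | starting material
9 | (5S)-1,5-bis(tert-butyldimethylsilyloxy)-8-hydroxy-5,9-dimethyldec-9-en-3-yn-2-one (C8 epimers) | CC(C)(C)[Si](C)(C)OCC(=O)C#C[C@@](C)(O[Si](C)(C)C(C)(C)C)CCC(O)C(C)=C | intermediate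
10 | (5S)-5-(tert-butyldimethylsilyloxy)-1,8-dihydroxy-5,9-dimethyldec-9-en-3-yn-2-one | OCC(=O)C#C[C@@](C)(O[Si](C)(C)C(C)(C)C)CCC(O)C(C)=C | intermediate
11 | 5-[(2S)-2-(tert-butyldimethylsilyloxy)-5-hydroxy-6-methylhept-6-en-2-yl]furan-3(2H)-one (side-chain C5 epimers) | O=C1COC(=C1)[C@@](C)(O[Si](C)(C)C(C)(C)C)CCC(O)C(C)=C | intermediate
12 | 5-[(2S)-2-(tert-butyldimethylsilyloxy)-6-methyl-5-oxohept-6-en-2-yl]furan-3(2H)-one | O=C1COC(=C1)[C@@](C)(O[Si](C)(C)C(C)(C)C)CCC(=O)C(C)=C | intermediate
13 | (6S)-6-(tert-butyldimethylsilyloxy)-6-[4-(tert-butyldimethylsilyloxy)furan-2-yl]-2-methylhept-1-en-3-one | CC(C)(C)[Si](C)(C)Oc1coc(c1)[C@@](C)(O[Si](C)(C)C(C)(C)C)CCC(=O)C(C)=C | intermediate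
14 | cycloadduct silyl enol ether: 2,8-bis(silyloxy)-4a,8-dimethyl-3,8a-epoxy-octahydronaphthalen-5-one with C1=C2 enol ether; oxygen bridge syn to C5 and anti to the C4a methyl; C8 silyloxy anti to the bridge | CC(C)(C)[Si](C)(C)OC=1[C@@H]2C[C@@]3(C)C(=O)CC[C@](C)(O[Si](C)(C)C(C)(C)C)[C@]3(O2)C=1 | intermediate
15 | oxa-bridged diketone: 8-(tert-butyldimethylsilyloxy)-4a,8-dimethyl-3,8a-epoxydecalin-2,5-dione, same relative configuration as 14 (8S) | O=C1[C@@H]2C[C@@]3(C)C(=O)CC[C@](C)(O[Si](C)(C)C(C)(C)C)[C@]3(O2)C1 | intermediate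
16 | 4,4-dimethylcyclopent-2-en-1-one | CC1(C)C=CC(=O)C1 | starting material
17 | aldol adduct of 15 (C2 tertiary alcohol bearing the 2,2-dimethyl-5-oxocyclopent-3-en-1-yl group; mixture at C2 and C1′) | O=C1C=CC(C)(C)C1C1(O)[C@@H]2C[C@@]3(C)C(=O)CC[C@](C)(O[Si](C)(C)C(C)(C)C)[C@]3(O2)C1 | intermediate
18 | C2 methanesulfonate of 17 | O=C1C=CC(C)(C)C1C1(OS(C)(=O)=O)[C@@H]2C[C@@]3(C)C(=O)CC[C@](C)(O[Si](C)(C)C(C)(C)C)[C@]3(O2)C1 | intermediate
19 | oxa-bridged dienone: 2-(2,2-dimethyl-5-oxocyclopent-3-en-1-ylidene) derivative of the 3,8a-epoxydecalin-5-one (alkene isomers) | O=C1C=CC(C)(C)C1=C1[C@@H]2C[C@@]3(C)C(=O)CC[C@](C)(O[Si](C)(C)C(C)(C)C)[C@]3(O2)C1 | intermediate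
20 | 5-bromo-5,6-ene analogue of 19 (C5 alkenyl bromide) | O=C1C=CC(C)(C)C1=C1[C@@H]2C[C@@]3(C)C(Br)=CC[C@](C)(O[Si](C)(C)C(C)(C)C)[C@]3(O2)C1 | intermediate
21 | ring-opened hydroxy enone: 5-(decalin-2-yl)-4,4-dimethylcyclopent-2-enone with C2=C3 and C5=C6 (5-bromo) alkenes, free C8a–OH, C8 silyl ether (C1′ epimers) | O=C1C=CC(C)(C)C1C1=CC[C@@]2(C)C(Br)=CC[C@](C)(O[Si](C)(C)C(C)(C)C)[C@]2(O)C1 | intermediate
22 | C1′-methyl derivative of 21 (quaternary C1′, configuration of the target) | O=C1C=CC(C)(C)[C@]1(C)C1=CC[C@@]2(C)C(Br)=CC[C@](C)(O[Si](C)(C)C(C)(C)C)[C@]2(O)C1 | intermediate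
23 | C4′-bromo trimethylsilyl enol ether of 22 with C8a trimethylsilyl ether | C[Si](C)(C)OC1=C[C@H](Br)C(C)(C)[C@]1(C)C1=CC[C@@]2(C)C(Br)=CC[C@](C)(O[Si](C)(C)C(C)(C)C)[C@]2(O[Si](C)(C)C)C1 | intermediate
24 | β-bromo ketone: C4′ bromide cis to the decalinyl group, C2′ ketone, C2=C3 alkene | O=C1C[C@H](Br)C(C)(C)[C@]1(C)C1=CC[C@@]2(C)C(Br)=CC[C@](C)(O[Si](C)(C)C(C)(C)C)[C@]2(O)C1 | intermediate
25 | 2,3-epoxide of 24, oxygen on the face of the C8a hydroxyl | O=C1C[C@H](Br)C(C)(C)[C@]1(C)[C@]12O[C@H]1C[C@@]3(C)C(Br)=CC[C@](C)(O[Si](C)(C)C(C)(C)C)[C@]3(O)C2 | intermediate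
26 | triol: C2, C8a and C2′ hydroxyls free, C8 silyl ether, C4′ bromide, C5 alkenyl bromide | CC1(C)[C@@H](Br)C[C@@H](O)[C@@]1(C)[C@]1(O)CC[C@@]2(C)C(Br)=CC[C@](C)(O[Si](C)(C)C(C)(C)C)[C@]2(O)C1 | intermediate
27 | C8 tert-butyldimethylsilyl ether of the target | CC1(C)[C@@H](Br)C[C@@H](O)[C@@]1(C)[C@]1(O)CC[C@@]2(C)[C@H](Br)CC[C@](C)(O[Si](C)(C)C(C)(C)C)[C@]2(O)C1 | intermediate
28 | target, (2S,4aR,5R,8S,8aS)-5-bromo-2-[(1S,2R,4S)-4-bromo-2-hydroxy-1,5,5-trimethylcyclopentyl]-4a,8-dimethyldecahydronaphthalene-2,8,8a-triol | CC1(C)[C@@H](Br)C[C@@H](O)[C@@]1(C)[C@]1(O)CC[C@@]2(C)[C@H](Br)CC[C@](C)(O)[C@]2(O)C1 | target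

Total step count: 19. Longest linear sequence: 19 steps from geraniol (8 and 16 are purchased).

Steps most likely to fail

Step 10. What may go wrong: silylation of the enone instead of the furanone, a cycloaddition equilibrium that stays on the furan side, or opening of the oxygen bridge by β-elimination at C8a while the enol ether is hydrolysed. The fallback sets out from 11 and returns at 15. The furanone carbonyl of 11 is reduced with i-Bu2AlH (CH2Cl2, −78 °C) and the dihydrofuranol is dehydrated on mildly acidic work-up to the 2-alkylfuran alcohol F1. Dess–Martin oxidation gives the furan enone F2. The intramolecular furan Diels–Alder reaction promoted by MeAlCl2 (CH2Cl2, −78 °C) gives the oxanorbornene ketone F3 with the same exo tether and the same facial control. BH3·THF followed by NaBO3 places boron on the exo face at C2 (the alkene carbon remote from the quaternary C8a) and reduces the C5 ketone, giving the diol F4. Double Dess–Martin oxidation returns the diketone 15.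

Step 14. What may go wrong: poor facial selectivity at C1′, because the substrate has no bias of its own and the catalyst may not discriminate the faces of the hindered enolate (the cinchonine-derived pseudoenantiomer would be tried first if the sense is opposite), or migration of the alkene through reprotonation of the extended enolate. The fallback uses a temporary silicon tether, sets out from 21 and returns at 22. The C8a hydroxyl of 21 is silylated with (bromomethyl)chlorodimethylsilane and imidazole to the bromomethylsilyl ether F5. KN(SiMe3)2 (THF, −78 to 0 °C, high dilution) forms the extended enolate, in which the gem-dimethyl carbon lies next to the vinylic C3–H, and the tethered CH2Br alkylates C1′ from the face of the C8a oxygen to give the seven-membered cyclic siloxane F6. Bu4NF in wet DMF at 70 °C cleaves the Si–O and Si–C bonds (protodesilylation), leaving the C1′ methyl and the C8a hydroxyl of 22.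

Step 15. What may go wrong: loss of HBr back to the enone on work-up, incomplete equilibration to the cis-1,3 isomer, or addition of adventitious HBr to the C2=C3 alkene. The fallback sets out from 22 and returns at 24. Nucleophilic epoxidation (H2O2, NaOH, MeOH, 0 °C) on the enone face of the C1′ methyl gives the epoxy ketone F7. SmI2 (THF/MeOH, −90 °C) cleaves the α C–O bond to give the β-hydroxy ketone F8, with the C4′ hydroxyl trans to the decalinyl group. Appel bromination (PPh3, CBr4, CH2Cl2, 0 °C) with inversion gives 24.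

Further compounds
F1 | step 10 | (2S)-2-(tert-butyldimethylsilyloxy)-2-(furan-2-yl)-6-methylhept-6-en-5-ol (C5 epimers) | c1coc(c1)[C@@](C)(O[Si](C)(C)C(C)(C)C)CCC(O)C(C)=C
F2 | step 10 | (6S)-6-(tert-butyldimethylsilyloxy)-6-(furan-2-yl)-2-methylhept-1-en-3-one | c1coc(c1)[C@@](C)(O[Si](C)(C)C(C)(C)C)CCC(=O)C(C)=C
F3 | step 10 | oxanorbornene ketone: 8-(tert-butyldimethylsilyloxy)-4a,8-dimethyl-3,8a-epoxy-1,2-ene-decalin-5-one, relative configuration as in 15 | C=1[C@@H]2C[C@@]3(C)C(=O)CC[C@](C)(O[Si](C)(C)C(C)(C)C)[C@]3(O2)C=1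
F4 | step 10 | 3,8a-epoxydecalin-2,5-diol with C8 silyl ether (carbinol centres uncontrolled) | OC1[C@@H]2C[C@@]3(C)C(O)CC[C@](C)(O[Si](C)(C)C(C)(C)C)[C@]3(O2)C1
F5 | step 14 | C8a (bromomethyl)dimethylsilyl ether of 21 | O=C1C=CC(C)(C)C1C1=CC[C@@]2(C)C(Br)=CC[C@](C)(O[Si](C)(C)C(C)(C)C)[C@]2(O[Si](C)(C)CBr)C1
F6 | step 14 | cyclic siloxane with a C1′–CH2–SiMe2–O–C8a bridge | O=C1C=CC(C)(C)[C@]1(C4)C1=CC[C@@]2(C)C(Br)=CC[C@](C)(O[Si](C)(C)C(C)(C)C)[C@]2(O[Si](C)(C)4)C1
F7 | step 15 | 3′,4′-epoxy ketone of 22, epoxide on the face of the C1′ methyl | O=C1[C@H]3O[C@H]3C(C)(C)[C@]1(C)C1=CC[C@@]2(C)C(Br)=CC[C@](C)(O[Si](C)(C)C(C)(C)C)[C@]2(O)C1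
F8 | step 15 | C4′ β-hydroxy ketone, hydroxyl trans to the decalinyl group | O=C1C[C@@H](O)C(C)(C)[C@]1(C)C1=CC[C@@]2(C)C(Br)=CC[C@](C)(O[Si](C)(C)C(C)(C)C)[C@]2(O)C1
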